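**Strategy.** Each 2,2-dimethyloxepan-3-one ring (O1, C2–C7; C6 and C7 shared with a cyclohexane) is disconnected at the C2–C3 bond between CMe2 and C=O. The feature exploited is that C2 is an oxygen-bearing carbon beside the C3 carbonyl, i.e. an ester carbon in disguise. In one operation a titanium-alkylidene olefinic-ester cyclization closes both seven-membered rings: the acetate on the C7 oxygen supplies C2 and one methyl, the terminus of a butenyl chain on quaternary C6 supplies C3, and C2=C3 forms by ring-closing carbonyl–olefin metathesis; epoxidation/methyl transfer and oxidation then give CMe2–C=O. The precursor is an ethylene-linked bis-cyclohexane bearing two acetates, two silyl ethers and two butenyl groups.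

Key step: step 14

Remark on the chemistry: carbons are numbered along the C24 chain as in squalene (C2/C23 = CMe2, C3/C22 = C=O, C6/C19 = quaternary C–Me, C7/C18 = C–O, C10/C15 = C(Me)OAc, C11/C14 = ring CH, C12–C13 = bridge; ring A = C6–C11, ring B = C14–C19); the target is not C2-symmetric, because the acetate is cis to the angular methyl in ring A (C10) and trans in ring B (C15), which steps 8–11 address; vinyllithium is generated from Sn(CH=CH2)4 and MeLi, and DMDO is used as an acetone solution.

**Step 1**
Reactants: 1 hex-5-en-1-yne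
Product: 4 (2E)-3-methylhepta-2,6-dien-1-ol, via alkenylalane 2 (not isolated), via lithium alanate 3 (not isolated)
Conditions: AlMe3, Cp2ZrCl2 (cat.), CH2Cl2, rt; n-BuLi, THF, −78 °C; (CH2O)n, −78 °C → rt
Reagents that add atoms: trimethylaluminium C[Al](C)C; paraformaldehyde (formaldehyde unit) C=O
Why: Negishi carboalumination adds methyl and aluminium syn across the terminal alkyne with methyl at the internal carbon, and the alkenylalanate is hydroxymethylated with retention, so the trisubstituted alkene should be formed as the E isomer while the remote terminal alkene stays inert.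

**Step 2**
Reactants: 4 (2E)-3-methylhepta-2,6-dien-1-ol
Product: 5 [(2S,3S)-3-(but-3-en-1-yl)-3-methyloxiran-2-yl]methanol
Conditions: Ti(OiPr)4 (cat.), L-(+)-diethyl tartrate (cat.), t-BuOOH, 4 Å MS, CH2Cl2, −20 °C
Reagents that add atoms: tert-butyl hydroperoxide CC(C)(C)OO
Why: Sharpless asymmetric epoxidation oxidises only the allylic alkene, and the L-(+)-tartrate complex should set both epoxide carbons (2S,3S), as it does for geraniol.

**Step 3**
Reactants: 5 [(2S,3S)-3-(but-3-en-1-yl)-3-methyloxiran-2-yl]methanol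
Product: 6 (2R,3S)-3-(but-3-en-1-yl)-2-(iodomethyl)-3-methyloxirane
Conditions: I2, PPh3, imidazole, Et2O/MeCN, 0 °C
Reagents that add atoms: iodine II
Why: Appel-type iodination of the primary alcohol under imidazole buffering leaves the epoxide and its stereocentres untouched (the descriptor at C2 changes only through priorities).

**Step 4**
Reactants: 7 acetyltrimethylsilane; 8 cyclohexylamine
Product: 9 N-cyclohexyl-1-(trimethylsilyl)ethan-1-imine
Conditions: 4 Å MS, Et2O, rt
Reagents that add atoms: none
Why: Condensation of the acylsilane carbonyl with the primary amine (imine formation) gives the metalloenamine precursor needed for clean C-alkylation.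

**Step 5**
Reactants: 9 N-cyclohexyl-1-(trimethylsilyl)ethan-1-imine; 6 (2R,3S)-3-(but-3-en-1-yl)-2-(iodomethyl)-3-methyloxirane
Product: 11 3-[(2S,3S)-3-(but-3-en-1-yl)-3-methyloxiran-2-yl]-1-(trimethylsilyl)propan-1-one, via alkylated imine 10 (not isolated)
Conditions: LiN(iPr)2, THF, −78 → 0 °C; 6, −78 → −20 °C; then AcOH/NaOAc buffer (pH 5), H2O, 0 °C
Reagents that add atoms: water O
Why: Aza-enolate (metalloenamine) alkylation by SN2 at the primary iodide, followed by mild buffered imine hydrolysis, should give the acylsilane without opening the trisubstituted epoxide.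

**Step 6**
Reactants: 11 3-[(2S,3S)-3-(but-3-en-1-yl)-3-methyloxiran-2-yl]-1-(trimethylsilyl)propan-1-one (2 equiv)
Product: 14 (3Z,7Z)-1,10-bis[(2S,3S)-3-(but-3-en-1-yl)-3-methyloxiran-2-yl]-3,8-bis(trimethylsilyloxy)deca-3,7-diene, via silyl alkoxide 12 (not isolated), via siloxyallyllithium 13 (not isolated)
Conditions: vinyllithium (from Sn(CH=CH2)4 + MeLi), THF, −78 → −30 °C; then I2 (0.5 equiv per acylsilane), −78 °C
Reagents that add atoms: vinyllithium [Li]C=C
Why: 1,2-Addition of vinyllithium to the acylsilane, Brook rearrangement to the siloxyallyl anion and iodine-induced oxidative γ,γ-coupling should give the C2-symmetric dimer with the C12–C13 bond in place, the Z enol ether geometry following from the internally chelated siloxyallyllithium.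

**Step 7**
Reactants: 14 (3Z,7Z)-bis(silyl enol ether) bis-epoxide
Product: 15 (2S,2'S,3S,3'S,4S,4'S)-2,2'-(ethane-1,2-diyl)bis[3-(but-3-en-1-yl)-4-hydroxy-3-methylcyclohexan-1-one]
Conditions: MeAlCl2, CH2Cl2, −94 → −78 °C; then 1 M HCl, THF, 0 °C
Reagents that add atoms: none
Why: In each half a Lewis-acid-promoted epoxide-initiated cyclization terminated by the silyl enol ether proceeds through a chair in which C11 attacks C6 anti to the breaking C6–O bond, so the E epoxide fixes C6 (inversion) relative to C7 (retained), the Z enol ether places C12 equatorial with H-11 trans to the axial C6 methyl, and the oxocarbenium ion collapses to the C10 ketone.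

**Step 8**
Reactants: 15 C2-symmetric diketone diol
Product: 16 (2S,3S,4S)-3-(but-3-en-1-yl)-2-{2-[(1R,2S,3S)-2-(but-3-en-1-yl)-3-hydroxy-2-methyl-6-methylidenecyclohexyl]ethyl}-4-hydroxy-3-methylcyclohexan-1-one
Conditions: Ph3PCH3Br (1.0 equiv), KOtBu, THF, 0 °C → rt; recovered 15 recycled
Reagents that add atoms: methyltriphenylphosphonium bromide C[P+](c1ccccc1)(c1ccccc1)c1ccccc1.[Br-]
Why: Wittig methylenation with one equivalent of ylide desymmetrises the diketone, since the two ketones are homotopic (C2 axis) and mono-olefination therefore gives a single compound, expected in statistical admixture with recyclable 15 and the bis-alkene.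

**Step 9**
Reactants: 16 mono-methylidene ketone diol
Product: 17 (1R,2S,3S,4S)-3-(but-3-en-1-yl)-2-{2-[(1R,2S,3S)-2-(but-3-en-1-yl)-3-hydroxy-2-methyl-6-methylidenecyclohexyl]ethyl}-1,3-dimethylcyclohexane-1,4-diol
Conditions: MeMgBr (excess), THF, −78 → 0 °C
Reagents that add atoms: methylmagnesium bromide C[Mg]Br
Why: Grignard 1,2-addition should occur by equatorial attack, anti to the axial C6 methyl that blocks the axial trajectory (as in 3,3,5-trimethylcyclohexanone), giving the axial C10 hydroxyl cis to the C6 methyl.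

**Step 10**
Reactants: 17 triol with ring B exocyclic methylene
Product: 18 spiro-epoxide of 17 at C15 (1-oxaspiro[2.5]octane in ring B, epoxide oxygen equatorial and trans to the C19 methyl)
Conditions: mCPBA (1.05 equiv), NaHCO3, CH2Cl2, −20 → 0 °C
Reagents that add atoms: 3-chloroperbenzoic acid OOC(=O)c1cccc(Cl)c1
Why: Prilezhaev epoxidation should select the more nucleophilic 1,1-disubstituted exocyclic alkene over the two monosubstituted alkenes and attack its equatorial face, anti to the axial C19 methyl.

**Step 11**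
Reactants: 18 spiro-epoxide
Product: 19 (1R,1'S,2S,2'S,3S,3'S,4S,4'S)-2,2'-(ethane-1,2-diyl)bis[3-(but-3-en-1-yl)-1,3-dimethylcyclohexane-1,4-diol]
Conditions: LiAlH4, THF, reflux
Reagents that add atoms: none
Why: Hydride SN2 opening of the spiro-epoxide at its CH2 carbon should give the equatorial C15 hydroxyl with an axial methyl, epimeric to the C10 centre made in step 9.

**Step 12**
Reactants: 19 tetraol
Product: 20 4,4'-di-O-acetate of 19 (acetates on C7 and C18, tertiary hydroxyls free)
Conditions: Ac2O, pyridine, DMAP (cat.), CH2Cl2, 0 °C → rt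
Reagents that add atoms: acetic anhydride CC(=O)OC(C)=O
Why: DMAP-catalysed acylation discriminates the two secondary alcohols from the hindered tertiary ones.

**Step 13**
Reactants: 20 diacetate diol
Product: 21 1,1'-bis(triethylsilyl) ether of 20
Conditions: Et3SiOTf, 2,6-lutidine, CH2Cl2, −78 → 0 °C
Reagents that add atoms: triethylsilyl trifluoromethanesulfonate CC[Si](CC)(CC)OS(=O)(=O)C(F)(F)F
Why: Silyl triflate silylation masks the two tertiary alcohols against the protic-sensitive titanium alkylidene of the next step.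

**Step 14**
Reactants: 21 bis(silyl ether) diacetate
Product: 23 1,2-bis[2,5a,7-trimethyl-7-(triethylsilyloxy)-4,5,5a,6,7,8,9,9a-octahydro-1-benzoxepin-6-yl]ethane (trans ring fusions, configurations as in 21), via titanium alkylidene 22 (not isolated)
Conditions: TiCl4, TMEDA, Zn, PbCl2 (cat.), CH3CHBr2, THF/CH2Cl2, 65 °C
Reagents that add atoms: none
Why: The Takai–Utimoto-type titanium ethylidene first undergoes [2+2] cycloaddition/cycloreversion with each terminal alkene (loss of propene) to give a titanium alkylidene at C3/C22, which then olefinates the neighbouring acetate carbonyl through an oxatitanacyclobutane, expelling a titanium oxo species and forging C2=C3 and C22=C23. The closest known reaction type is the olefinic-ester cyclization to cyclic enol ethers with reduced titanium alkylidenes (ring-closing carbonyl–olefin metathesis), established for fused six- and seven-membered ethers. Each oxepene is closed as a seven-membered ring by intramolecular carbonyl olefination between the alkylidene carbon (C3) and the ester carbon (C2), the new double bond being endocyclic. No stereocentre is created and C6/C7 and C18/C19 are untouched. The step needs alkene metathesis to precede direct ethylidenation of the acetates (which would give acyclic enol ethers) and ring closure to beat oligomerisation; the bulky ethylidene reagent favours the alkene-first pathway, the trans-diequatorial C7 acetate and C6 butenyl chain are held within reach on the chair, and the tertiary alcohols are silylated.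

**Step 15**
Reactants: 23 bis-oxepene
Product: 25 bis(2,2-dimethyloxepan-3-ol) derived from 23 (carbinol configuration at C3/C22 undefined and inconsequential), via bis-epoxide 24 (not isolated)
Conditions: DMDO, acetone/CH2Cl2, −78 → 0 °C; evaporate; AlMe3, CH2Cl2, −78 → −20 °C
Reagents that add atoms: dimethyldioxirane CC1(C)OO1; trimethylaluminium C[Al](C)C
Why: Dioxirane epoxidation of the electron-rich enol ethers, then Lewis-acid opening to the tertiary oxocarbenium ion with methyl transfer from aluminium (C-glycoside-type epoxide opening), should install the second methyl on C2/C23 and leave C3/C22 as secondary alcohols.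

**Step 16**
Reactants: 25 diol
Product: 26 bis(triethylsilyl) ether of the diketone (2,2-dimethyloxepan-3-ones in both halves)
Conditions: Dess–Martin periodinane, NaHCO3, CH2Cl2, rt
Reagents that add atoms: none
Why: Dess–Martin oxidation converts both secondary alcohols into the ketones, and the adjacent C2/C23 carbons are quaternary so nothing can epimerise.

**Step 17**
Reactants: 26 bis(silyl ether) diketone
Product: 27 diketone diol (tertiary alcohols at C10 and C15 free)
Conditions: Bu4NF, THF, 0 °C → rt
Reagents that add atoms: none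
Why: Fluoride-mediated cleavage of the tertiary silyl ethers is compatible with the ketones, which have no β-leaving group.

**Step 18**
Reactants: 27 diketone diol
Product: 28 target CNP0325605.1, 1,2-bis(7-acetoxy-2,2,5a,7-tetramethyl-3-oxodecahydro-1-benzoxepin-6-yl)ethane with (5aS,6S,7R,9aS) in one half and (5aS,6S,7S,9aS) in the other
Conditions: Ac2O, Sc(OTf)3 (cat.), MeCN, −20 °C
Reagents that add atoms: acetic anhydride CC(=O)OC(C)=O
Why: Sc(OTf)3-catalysed acylation with the anhydride should acetylate both hindered tertiary alcohols at low temperature without elimination, the ketones being inert.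

**Compound list**

1 | hex-5-en-1-yne | C#CCCC=C | starting material
2 | (E)-dimethyl(2-methylhexa-1,5-dien-1-yl)alane | C=CCC/C(C)=C/[Al](C)C | intermediate
3 | lithium (E)-butyldimethyl(2-methylhexa-1,5-dien-1-yl)aluminate | [Li+].C=CCC/C(C)=C/[Al-](C)(C)CCCC | intermediate
4 | (2E)-3-methylhepta-2,6-dien-1-ol | C=CCC/C(C)=C/CO | intermediate
5 | [(2S,3S)-3-(but-3-en-1-yl)-3-methyloxiran-2-yl]methanol | OC[C@@H]1O[C@@]1(C)CCC=C | intermediate
6 | (2R,3S)-3-(but-3-en-1-yl)-2-(iodomethyl)-3-methyloxirane | IC[C@@H]1O[C@@]1(C)CCC=C | intermediate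
7 | acetyltrimethylsilane | CC(=O)[Si](C)(C)C | starting material
8 | cyclohexylamine | NC1CCCCC1 | starting material
9 | N-cyclohexyl-1-(trimethylsilyl)ethan-1-imine | CC(=NC1CCCCC1)[Si](C)(C)C | intermediate
10 | N-cyclohexyl imine of acylsilane 11 | C[Si](C)(C)C(=NC1CCCCC1)CC[C@@H]2O[C@@]2(C)CCC=C | intermediate
11 | 3-[(2S,3S)-3-(but-3-en-1-yl)-3-methyloxiran-2-yl]-1-(trimethylsilyl)propan-1-one | C[Si](C)(C)C(=O)CC[C@@H]1O[C@@]1(C)CCC=C | intermediate
12 | lithium alkoxide from vinyl addition to 11 (carbinol centre undefined) | [Li+].[O-]C(C=C)(CC[C@@H]1O[C@@]1(C)CCC=C)[Si](C)(C)C | intermediate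
13 | (Z)-siloxyallyllithium from Brook rearrangement of 12 | [Li+].[CH2-]/C=C(\O[Si](C)(C)C)CC[C@@H]1O[C@@]1(C)CCC=C | intermediate
14 | (3Z,7Z)-1,10-bis[(2S,3S)-3-(but-3-en-1-yl)-3-methyloxiran-2-yl]-3,8-bis(trimethylsilyloxy)deca-3,7-diene | C[Si](C)(C)O/C(CC[C@@H]1O[C@@]1(C)CCC=C)=C\CC/C=C(\O[Si](C)(C)C)CC[C@@H]1O[C@@]1(C)CCC=C | intermediate
15 | (2S,2'S,3S,3'S,4S,4'S)-2,2'-(ethane-1,2-diyl)bis[3-(but-3-en-1-yl)-4-hydroxy-3-methylcyclohexan-1-one] | O=C1CC[C@H](O)[C@@](C)(CCC=C)[C@@H]1CC[C@H]1[C@](C)(CCC=C)[C@@H](O)CCC1=O | intermediate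
16 | mono-methylidene ketone diol (ring A ketone, ring B exocyclic methylene) | O=C1CC[C@H](O)[C@@](C)(CCC=C)[C@@H]1CC[C@H]1[C@](C)(CCC=C)[C@@H](O)CCC1=C | intermediate
17 | triol: ring A C10 tertiary alcohol (OH cis to C6 methyl), ring B exocyclic methylene | O[C@]1(C)CC[C@H](O)[C@@](C)(CCC=C)[C@@H]1CC[C@H]1[C@](C)(CCC=C)[C@@H](O)CCC1=C | intermediate
18 | spiro-epoxide of 17 at C15 (epoxide oxygen trans to C19 methyl) | O[C@]1(C)CC[C@H](O)[C@@](C)(CCC=C)[C@@H]1CC[C@H]1[C@](C)(CCC=C)[C@@H](O)CC[C@@]12CO2 | intermediate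
19 | (1R,1'S,2S,2'S,3S,3'S,4S,4'S)-2,2'-(ethane-1,2-diyl)bis[3-(but-3-en-1-yl)-1,3-dimethylcyclohexane-1,4-diol] | O[C@]1(C)CC[C@H](O)[C@@](C)(CCC=C)[C@@H]1CC[C@H]1[C@](C)(CCC=C)[C@@H](O)CC[C@]1(C)O | intermediate
20 | 4,4'-di-O-acetate of 19 | O[C@]1(C)CC[C@H](OC(C)=O)[C@@](C)(CCC=C)[C@@H]1CC[C@H]1[C@](C)(CCC=C)[C@@H](OC(C)=O)CC[C@]1(C)O | intermediate
21 | 1,1'-bis(triethylsilyl) ether of 20 | CC[Si](CC)(CC)O[C@]1(C)CC[C@H](OC(C)=O)[C@@](C)(CCC=C)[C@@H]1CC[C@H]1[C@](C)(CCC=C)[C@@H](OC(C)=O)CC[C@]1(C)O[Si](CC)(CC)CC | intermediate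
22 | bis(titanium alkylidene) of 21 at C3 and C22 (ligands on titanium not shown) | CC[Si](CC)(CC)O[C@]1(C)CC[C@H](OC(C)=O)[C@@](C)(CCC=[Ti])[C@@H]1CC[C@H]1[C@](C)(CCC=[Ti])[C@@H](OC(C)=O)CC[C@]1(C)O[Si](CC)(CC)CC | intermediate
23 | 1,2-bis[2,5a,7-trimethyl-7-(triethylsilyloxy)-4,5,5a,6,7,8,9,9a-octahydro-1-benzoxepin-6-yl]ethane | CC[Si](CC)(CC)O[C@]1(C)CC[C@@H]2OC(C)=CCC[C@@]2(C)[C@@H]1CC[C@H]1[C@]2(C)CCC=C(C)O[C@H]2CC[C@]1(C)O[Si](CC)(CC)CC | intermediate
24 | bis(enol ether epoxide) of 23 (epoxide configuration undefined) | CC[Si](CC)(CC)O[C@]1(C)CC[C@@H]2OC3(C)OC3CC[C@@]2(C)[C@@H]1CC[C@H]1[C@]2(C)CCC3OC3(C)O[C@H]2CC[C@]1(C)O[Si](CC)(CC)CC | intermediate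
25 | bis(2,2-dimethyloxepan-3-ol), bis(triethylsilyl) ether (C3/C22 carbinols undefined) | CC[Si](CC)(CC)O[C@]1(C)CC[C@@H]2OC(C)(C)C(O)CC[C@@]2(C)[C@@H]1CC[C@H]1[C@]2(C)CCC(O)C(C)(C)O[C@H]2CC[C@]1(C)O[Si](CC)(CC)CC | intermediate
26 | bis(2,2-dimethyloxepan-3-one), bis(triethylsilyl) ether | CC[Si](CC)(CC)O[C@]1(C)CC[C@@H]2OC(C)(C)C(=O)CC[C@@]2(C)[C@@H]1CC[C@H]1[C@]2(C)CCC(=O)C(C)(C)O[C@H]2CC[C@]1(C)O[Si](CC)(CC)CC | intermediate
27 | diketone diol (C10 and C15 tertiary alcohols) | O[C@]1(C)CC[C@@H]2OC(C)(C)C(=O)CC[C@@]2(C)[C@@H]1CC[C@H]1[C@]2(C)CCC(=O)C(C)(C)O[C@H]2CC[C@]1(C)O | intermediate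
28 | CNP0325605.1 | CC(=O)O[C@]1(C)CC[C@@H]2OC(C)(C)C(=O)CC[C@@]2(C)[C@@H]1CC[C@H]1[C@]2(C)CCC(=O)C(C)(C)O[C@H]2CC[C@]1(C)OC(C)=O | target

**Totals.** Total step count: 18. Longest linear sequence: 17 steps (steps 1–3 and 5–18; step 4 prepares the imine 9).

**Steps most likely to fail**

1. Step 14 (double olefinic-ester cyclization). Direct ethylidenation of the acetate carbonyls may outpace alkylidene transfer to the hindered butenyl termini, giving acyclic enol ethers that do not cyclise, or only one of the two rings may close. Fallback, setting out from 21 and returning at 23: Petasis methylenation with Cp2TiMe2 (toluene, 65 °C) converts both acetates into isopropenyl ethers, giving the bis(isopropenyl ether) F1; ring-closing enol ether–olefin metathesis with the second-generation Grubbs catalyst RuCl2(=CHPh)(H2IMes)(PCy3) (benzene, 60 °C) then closes both oxepenes to 23.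

2. Step 8 (mono-methylenation of the C2-symmetric diketone). The statistical distribution between unreacted diketone, mono-alkene and bis-alkene limits throughput, and over-olefination cannot be suppressed by stoichiometry alone. Fallback, setting out from 6 and 11 and returning at 16, which makes the two halves different before ring formation:
   - Alkylation of the dianion of ethyl acetoacetate (NaH, then n-BuLi, THF) with 6 gives the epoxy β-keto ester F2.
   - NaH/PhNTf2 gives the (Z)-enol triflate F3.
   - Pd(PPh3)4-catalysed Kumada coupling with Me3SiCH2MgCl gives the allylsilane ester F4.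
   - (iBu)2AlH reduction (−78 °C) gives the allylic alcohol F5, and CBr4/PPh3 gives the allylic bromide F6.
   - The siloxyallyllithium 13 (from 11 and vinyllithium as in step 6) is alkylated at its γ-carbon by F6 to give the unsymmetrical bis-epoxide F7, which carries one silyl enol ether and one allylsilane terminator.
   - MeAlCl2 (CH2Cl2, −94 → −78 °C) then closes both rings; the allylsilane half should end as the exocyclic methylene and the enol-ether half as the ketone, which is 16.

3. Step 15 (epoxidation and methyl transfer). After epoxidation the tertiary oxocarbenium ion may lose a proton or undergo hydride shift faster than it captures methyl from aluminium. Fallback, setting out from 23 (through 24) and returning at 25: the bis-epoxide is opened with thiophenol to the hydroxy S,O-ketal F8, which is oxidised with mCPBA/NaHCO3 to the anomeric sulfone F9; AlMe3 at low temperature then displaces the sulfonyl group with methyl to give 25.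

**Further compounds**

F1 | step 14 | bis(isopropenyl ether) from methylenation of 21 | CC[Si](CC)(CC)O[C@]1(C)CC[C@H](OC(C)=C)[C@@](C)(CCC=C)[C@@H]1CC[C@H]1[C@](C)(CCC=C)[C@@H](OC(C)=C)CC[C@]1(C)O[Si](CC)(CC)CC
F2 | step 8 | ethyl 5-[(2S,3S)-3-(but-3-en-1-yl)-3-methyloxiran-2-yl]-3-oxopentanoate | CCOC(=O)CC(=O)CC[C@@H]1O[C@@]1(C)CCC=C
F3 | step 8 | (Z)-enol triflate of F2 | CCOC(=O)/C=C(\OS(=O)(=O)C(F)(F)F)CC[C@@H]1O[C@@]1(C)CCC=C
F4 | step 8 | ethyl (Z)-5-[(2S,3S)-3-(but-3-en-1-yl)-3-methyloxiran-2-yl]-3-[(trimethylsilyl)methyl]pent-2-enoate | CCOC(=O)/C=C(\C[Si](C)(C)C)CC[C@@H]1O[C@@]1(C)CCC=C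
F5 | step 8 | allylic alcohol from reduction of F4 | OC/C=C(\C[Si](C)(C)C)CC[C@@H]1O[C@@]1(C)CCC=C
F6 | step 8 | allylic bromide from F5 | BrC/C=C(\C[Si](C)(C)C)CC[C@@H]1O[C@@]1(C)CCC=C
F7 | step 8 | unsymmetrical bis-epoxide with one silyl enol ether and one allylsilane terminator | C[Si](C)(C)C/C(CC[C@@H]1O[C@@]1(C)CCC=C)=C\CC/C=C(\O[Si](C)(C)C)CC[C@@H]1O[C@@]1(C)CCC=C
F8 | step 15 | bis(2-methyl-2-phenylthio-oxepan-3-ol) from 24 | CC[Si](CC)(CC)O[C@]1(C)CC[C@@H]2OC(C)(Sc3ccccc3)C(O)CC[C@@]2(C)[C@@H]1CC[C@H]1[C@]2(C)CCC(O)C(C)(Sc3ccccc3)O[C@H]2CC[C@]1(C)O[Si](CC)(CC)CC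
F9 | step 15 | bis(anomeric phenyl sulfone) from F8 | CC[Si](CC)(CC)O[C@]1(C)CC[C@@H]2OC(C)(S(=O)(=O)c3ccccc3)C(O)CC[C@@]2(C)[C@@H]1CC[C@H]1[C@]2(C)CCC(O)C(C)(S(=O)(=O)c3ccccc3)O[C@H]2CC[C@]1(C)O[Si](CC)(CC)CC
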